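C1 is the ketone carbon, C20 the chain methyl, ring A the trihydroxyphenyl ring. Retrosynthetic cuts, in order: the three phenol masks, C1–C(ring A), the four Z-alkenes back to alkynes, then C12–C13, C6–C7, C9–C10 and C15–C16.
Enabling feature: C7, C10 and C13 are each a CH2 held between two Z-CH=CH units (C5=C6, C8=C9, C11=C12, C14=C15). Raised to the alkyne level, C12 becomes an acidic sp C–H and C13 a primary propargylic electrophile, so C12–C13 forms with no geometry at stake and the C17 hydroxyl stays free.
Forward order: C13–C20 chloro alcohol (C15–C16 bond, one step); C7–C12 silyl-capped diyne bromide (C9–C10 bond); C1–C6 Weinreb amide; C6–C7; then C12–C13 completes the C20 skipped tetrayne.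
The helper (alkyne oxidation level) is removed in one fourfold syn semihydrogenation that sets all four Z double bonds together. Ring A, bought as phloroglucinol, is then joined to C1 as its tris-MOM aryllithium and unmasked last.
Stereochemistry: C17 (R) comes unchanged from (R)-2-propyloxirane, opened at its CH2; the four Z geometries come from syn addition of H2.

Key step: step 7

Assumption: (R)-2-propyloxirane of high enantiomeric purity is taken as a commercial starting material.

Step 1
Reactants: 1 3-chloroprop-1-yne (propargyl chloride); 2 (R)-2-propyloxirane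
Product: 4 (4R)-8-chlorooct-6-yn-4-ol, via chloropropynyllithium 3 (not isolated)
Conditions: 1 (1.5 equiv), n-BuLi, THF, −78 °C; BF3·OEt2, −78 °C; then 2, −78 °C; H2O quench
Reagents that add atoms: none
Why: BF3-promoted opening of a terminal epoxide by an alkynyllithium (Yamaguchi–Hirao alkynylation): at −78 °C the sp C–H of 1 is deprotonated faster than the C–Cl bond is attacked, the alkynyl carbon (future C15) enters at the unsubstituted epoxide carbon (future C16), and the C–O bond at the stereocentre (future C17) is never broken, so the R configuration of 2 is carried over unchanged.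

Step 2
Reactants: 5 (3-bromoprop-1-yn-1-yl)trimethylsilane; 6 prop-2-yn-1-ol
Product: 9 6-(trimethylsilyl)hexa-2,5-diyn-1-ol, via silylpropargyl iodide 7 (not isolated), via alkynylcopper 8 (not isolated)
Conditions: CuI, NaI, K2CO3, dry DMF, rt, Ar
Reagents that add atoms: none
Why: Copper-mediated sp–sp3 coupling of a terminal alkyne with a propargylic halide under carbonate base and iodide activation, the standard entry to 1,4-diynes, which tolerates the free hydroxyl and, in dry DMF, the C-silyl cap that later becomes the C12–H.

Step 3
Reactants: 9 6-(trimethylsilyl)hexa-2,5-diyn-1-ol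
Product: 10 (6-bromohexa-1,4-diyn-1-yl)trimethylsilane
Conditions: CBr4, PPh3, CH2Cl2, 0 °C
Reagents that add atoms: tetrabromomethane, BrC(Br)(Br)Br
Why: Appel reaction, whose neutral conditions turn the primary propargylic alcohol (C7) into the bromide by SN2 displacement of the oxyphosphonium group without disturbing the base-sensitive 1,4-diyne or the silyl cap.

Step 4
Reactants: 11 hex-5-ynoic acid
Product: 13 N-methoxy-N-methylhex-5-ynamide, via acyl imidazole 12 (not isolated)
Conditions: 1,1'-carbonyldiimidazole (CDI), CH2Cl2, rt; then MeNH(OMe)·HCl, rt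
Reagents that add atoms: N,O-dimethylhydroxylamine hydrochloride, CNOC.Cl
Why: Weinreb amide formation by way of the acyl imidazole, a mild activation that leaves the terminal alkyne untouched and installs at C1 the acyl donor needed for the late ketone synthesis.

Step 5
Reactants: 13 N-methoxy-N-methylhex-5-ynamide; 10 (6-bromohexa-1,4-diyn-1-yl)trimethylsilane
Product: 16 N-methoxy-N-methyl-12-(trimethylsilyl)dodeca-5,8,11-triynamide, via diynyl iodide 14 (not isolated), via alkynylcopper 15 (not isolated)
Conditions: CuI, NaI, K2CO3, dry DMF, rt, Ar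
Reagents that add atoms: none
Why: Second copper-mediated alkyne–propargylic halide coupling (forms C6–C7), in which only 13 carries a free sp C–H because the alkyne terminus of 10 is capped by silicon, so self-coupling of 10 is excluded.

Step 6
Reactants: 16 N-methoxy-N-methyl-12-(trimethylsilyl)dodeca-5,8,11-triynamide
Product: 17 N-methoxy-N-methyldodeca-5,8,11-triynamide
Conditions: n-Bu4NF, AcOH, THF, 0 °C, Ar; short silica plug, used at once
Reagents that add atoms: none
Why: Fluoride-induced protodesilylation of an alkynylsilane, buffered by AcOH so that no basic species is present that could shift the doubly propargylic protons at C7 and C10.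

Step 7
Reactants: 17 N-methoxy-N-methyldodeca-5,8,11-triynamide; 4 (4R)-8-chlorooct-6-yn-4-ol
Product: 20 (17R)-17-hydroxy-N-methoxy-N-methylicosa-5,8,11,14-tetraynamide, via propargylic iodide 18 (not isolated), via alkynylcopper 19 (not isolated)
Conditions: CuI, NaI, K2CO3, dry degassed DMF, rt, Ar, dark
Reagents that add atoms: none
Why: K2CO3 in DMF metallates only the terminal sp C–H of 17 (C12), acidified by π-coordination to CuI, to give alkynylcopper 19, while NaI turns chloride 4 into the more reactive propargylic iodide 18 (Finkelstein exchange); the soft acetylide then displaces iodide at the primary carbon C13 in an SN2-type process (oxidative addition and reductive elimination at copper) and returns CuI. The closest known reaction type is the copper-mediated coupling of terminal alkynes with propargylic halides that is used to build methylene-skipped polyynes of the polyunsaturated fatty acid class. No ring is closed and no stereocentre is created; C17 lies four atoms from the reacting carbon and its C–O bond is not involved, so the R configuration is carried through. The step needs attack at C13 rather than at C15 (SN2′, allene), C- rather than O-alkylation, and no prototropic shift of the 1,4-diyne units: the unhindered primary C13 and the soft nucleophile favour direct substitution, carbonate is too weak to deprotonate the C17 hydroxyl, and a weak heterogeneous base at room temperature under argon spares the doubly propargylic CH2 groups (C7, C10, C13) and prevents oxidative dimerisation of the acetylide. Because geometry does not exist at the alkyne level, this one union delivers the whole C1–C20 chain with its only stereocentre, without any protecting group on oxygen, and leaves all four Z-alkenes to a single later reduction.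

Step 8
Reactants: 20 (17R)-17-hydroxy-N-methoxy-N-methylicosa-5,8,11,14-tetraynamide
Product: 21 (5Z,8Z,11Z,14Z,17R)-17-hydroxy-N-methoxy-N-methylicosa-5,8,11,14-tetraenamide
Conditions: H2 (1 atm, gas burette), Pd/CaCO3 poisoned with Pb(OAc)2 (Lindlar catalyst), quinoline, EtOAc, 10 °C, stopped after four equivalents of H2; chromatography on AgNO3-impregnated silica
Reagents that add atoms: none
Why: Lindlar semihydrogenation applied fourfold, a transformation with close precedent on methylene-skipped tetraynes: each alkyne binds to the poisoned palladium surface more strongly than the alkene it gives and receives both hydrogens from the same face, so that C5=C6, C8=C9, C11=C12 and C14=C15 are all set Z in one operation, while the amide, the hydroxyl and C17 are not affected.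

Step 9
Reactants: 22 benzene-1,3,5-triol (phloroglucinol)
Product: 23 1,3,5-tris(methoxymethoxy)benzene
Conditions: NaH, MOMCl, DMF, 0 °C to rt
Reagents that add atoms: chloromethyl methyl ether (MOMCl), COCCl
Why: Williamson-type O-alkylation of the tris-phenoxide by the hard electrophile MOMCl, which favours O- over C-attack and gives acetal groups that later direct lithiation and fall off under mild acid.

Step 10
Reactants: 23 1,3,5-tris(methoxymethoxy)benzene; 21 (5Z,8Z,11Z,14Z,17R)-17-hydroxy-N-methoxy-N-methylicosa-5,8,11,14-tetraenamide
Product: 26 (5Z,8Z,11Z,14Z,17R)-17-hydroxy-1-[2,4,6-tris(methoxymethoxy)phenyl]icosa-5,8,11,14-tetraen-1-one, via aryllithium 24 (not isolated), via tetrahedral adduct 25 (not isolated)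
Conditions: 23 (3.2 equiv), n-BuLi (3.0 equiv), THF, 0 °C; then 21, −78 to 0 °C, Ar; H2O quench
Reagents that add atoms: none
Why: Directed ortho-metalation followed by Weinreb ketone synthesis: a position between two OMOM groups of 23 is lithiated (all three free positions are equivalent), one equivalent of 24 is spent on the C17 hydroxyl, a second adds to the amide to give the chelated adduct 25, which cannot collapse before the quench and so stops at the ketone stage, and the bis-allylic CH2 groups are not deprotonated by an aryllithium at or below 0 °C without activating additives.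

Step 11
Reactants: 26 (5Z,8Z,11Z,14Z,17R)-17-hydroxy-1-[2,4,6-tris(methoxymethoxy)phenyl]icosa-5,8,11,14-tetraen-1-one
Product: 27 (5Z,8Z,11Z,14Z,17R)-17-hydroxy-1-(2,4,6-trihydroxyphenyl)icosa-5,8,11,14-tetraen-1-one
Conditions: HCl (cat.), MeOH, 45 °C, Ar
Reagents that add atoms: none
Why: Acid-catalysed acetal exchange (MOM cleavage) in methanol, which carries the formaldehyde units away as dimethoxymethane; dilute methanolic acid of this kind is routinely used on polyunsaturated fatty acid derivatives without geometric or positional isomerisation and does not ionise the secondary homoallylic C17 alcohol, so geometry and configuration are kept.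

Compound list
1 | 3-chloroprop-1-yne (propargyl chloride) | C#CCCl | starting material
2 | (R)-2-propyloxirane | CCC[C@@H]1CO1 | starting material
3 | (3-chloroprop-1-yn-1-yl)lithium | [Li]C#CCCl | intermediate
4 | (4R)-8-chlorooct-6-yn-4-ol | CCC[C@@H](O)CC#CCCl | intermediate
5 | (3-bromoprop-1-yn-1-yl)trimethylsilane | C[Si](C)(C)C#CCBr | starting material
6 | prop-2-yn-1-ol | C#CCO | starting material
7 | (3-iodoprop-1-yn-1-yl)trimethylsilane | C[Si](C)(C)C#CCI | intermediate
8 | (3-hydroxyprop-1-yn-1-yl)copper | [Cu]C#CCO | intermediate
9 | 6-(trimethylsilyl)hexa-2,5-diyn-1-ol | C[Si](C)(C)C#CCC#CCO | intermediate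
10 | (6-bromohexa-1,4-diyn-1-yl)trimethylsilane | C[Si](C)(C)C#CCC#CCBr | intermediate
11 | hex-5-ynoic acid | C#CCCCC(=O)O | starting material
12 | 1-(1H-imidazol-1-yl)hex-5-yn-1-one | C#CCCCC(=O)n1ccnc1 | intermediate
13 | N-methoxy-N-methylhex-5-ynamide | C#CCCCC(=O)N(C)OC | intermediate
14 | (6-iodohexa-1,4-diyn-1-yl)trimethylsilane | C[Si](C)(C)C#CCC#CCI | intermediate
15 | {6-[methoxy(methyl)amino]-6-oxohex-1-yn-1-yl}copper | [Cu]C#CCCCC(=O)N(C)OC | intermediate
16 | N-methoxy-N-methyl-12-(trimethylsilyl)dodeca-5,8,11-triynamide | C[Si](C)(C)C#CCC#CCC#CCCCC(=O)N(C)OC | intermediate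
17 | N-methoxy-N-methyldodeca-5,8,11-triynamide | C#CCC#CCC#CCCCC(=O)N(C)OC | intermediate
18 | (4R)-8-iodooct-6-yn-4-ol | CCC[C@@H](O)CC#CCI | intermediate
19 | {12-[methoxy(methyl)amino]-12-oxododeca-1,4,7-triyn-1-yl}copper | [Cu]C#CCC#CCC#CCCCC(=O)N(C)OC | intermediate
20 | (17R)-17-hydroxy-N-methoxy-N-methylicosa-5,8,11,14-tetraynamide | CCC[C@@H](O)CC#CCC#CCC#CCC#CCCCC(=O)N(C)OC | intermediate
21 | (5Z,8Z,11Z,14Z,17R)-17-hydroxy-N-methoxy-N-methylicosa-5,8,11,14-tetraenamide | CCC[C@@H](O)C/C=C\C/C=C\C/C=C\C/C=C\CCCC(=O)N(C)OC | intermediate
22 | benzene-1,3,5-triol (phloroglucinol) | Oc1cc(O)cc(O)c1 | starting material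
23 | 1,3,5-tris(methoxymethoxy)benzene | COCOc1cc(OCOC)cc(OCOC)c1 | intermediate
24 | [2,4,6-tris(methoxymethoxy)phenyl]lithium | [Li]c1c(OCOC)cc(OCOC)cc1OCOC | intermediate
25 | dilithium (5Z,8Z,11Z,14Z,17R)-1-[methoxy(methyl)amino]-1-[2,4,6-tris(methoxymethoxy)phenyl]icosa-5,8,11,14-tetraene-1,17-diolate | [Li+].[Li+].CCC[C@@H]([O-])C/C=C\C/C=C\C/C=C\C/C=C\CCCC([O-])(N(C)OC)c1c(OCOC)cc(OCOC)cc1OCOC | intermediate
26 | (5Z,8Z,11Z,14Z,17R)-17-hydroxy-1-[2,4,6-tris(methoxymethoxy)phenyl]icosa-5,8,11,14-tetraen-1-one | CCC[C@@H](O)C/C=C\C/C=C\C/C=C\C/C=C\CCCC(=O)c1c(OCOC)cc(OCOC)cc1OCOC | intermediate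
27 | (5Z,8Z,11Z,14Z,17R)-17-hydroxy-1-(2,4,6-trihydroxyphenyl)icosa-5,8,11,14-tetraen-1-one | CCC[C@@H](O)C/C=C\C/C=C\C/C=C\C/C=C\CCCC(=O)c1c(O)cc(O)cc1O | target

Total number of steps: 11. Longest linear sequence: 8 steps (steps 2, 3, 5, 6, 7, 8, 10 and 11).

Steps most likely to fail

**Step 8.** Four alkynes on one molecule may be reduced unevenly. The last alkyne can lag while the first-formed alkenes begin to be saturated or isomerised, and the resulting mixture is hard to separate.

The fallback sets out from 4, 6, 13 and 5 and comes back at 21. It never reduces more than two alkynes in one operation.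
- Chloride 4 is coupled with 6 (CuI, NaI, K2CO3, DMF) to give (8R)-undeca-2,5-diyne-1,8-diol F1, which already holds the C12–C13 bond.
- Lindlar semihydrogenation of this polar, easily purified diol gives (2Z,5Z,8R)-undeca-2,5-diene-1,8-diol F2.
- An Appel reaction with one equivalent of CBr4/PPh3 at low temperature converts only the primary allylic hydroxyl, giving (4R,6Z,9Z)-11-bromoundeca-6,9-dien-4-ol F3.
- In parallel 13 is coupled with 5 under the same copper conditions to give N-methoxy-N-methyl-9-(trimethylsilyl)nona-5,8-diynamide F4. n-Bu4NF/AcOH desilylates this to N-methoxy-N-methylnona-5,8-diynamide F5.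
- Copper-mediated coupling of F5 with the Z-allylic bromide F3, a substitution known to keep the allylic geometry, gives (11Z,14Z,17R)-17-hydroxy-N-methoxy-N-methylicosa-11,14-dien-5,8-diynamide F6.
- The two remaining alkynes of F6 are semihydrogenated to 21.

**Step 7.** The terminal skipped triyne may undergo base-induced prototropic isomerisation or oxidative homocoupling before it is captured. Part of the substitution may also take the SN2′ course.

The fallback sets out from 9 and 4 and comes back at 20. It changes the order of chain assembly, so that C12–C13 is made on a small, sturdier diyne and the last union uses the robust monoyne 13 as the acetylide partner.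
- Compound 9 is desilylated (n-Bu4NF, AcOH, THF) to hexa-2,5-diyn-1-ol F7.
- F7 is coupled with 4 (CuI, NaI, K2CO3, DMF) to give (11R)-tetradeca-2,5,8-triyne-1,11-diol F8.
- One equivalent of CBr4/PPh3 at low temperature converts the primary propargylic hydroxyl, giving (4R)-14-bromotetradeca-6,9,12-triyn-4-ol F9.
- Copper-mediated coupling of F9 with 13 closes C6–C7 and gives 20.

**Step 10.** The hindered aryllithium may act as a base rather than as a nucleophile, either by elimination of formaldehyde from the N–OMe group or by enolisation at C2. Acyl transfer would then stay incomplete.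

The fallback sets out from 21 and comes back at 26. It replaces acyl substitution by carbonyl addition and oxidation.
- i-Bu2AlH (THF, −78 °C) reduces the Weinreb amide to (5Z,8Z,11Z,14Z,17R)-17-hydroxyicosa-5,8,11,14-tetraenal F10.
- Aryllithium 24 adds to the unhindered aldehyde at −78 °C to give (5Z,8Z,11Z,14Z,17R)-1-[2,4,6-tris(methoxymethoxy)phenyl]icosa-5,8,11,14-tetraene-1,17-diol F11 as both C1 epimers.
- MnO2 in CH2Cl2 oxidises only the electron-rich benzylic carbinol, not the C17 alcohol, to give 26.

Further compounds
F1 | step 8 | (8R)-undeca-2,5-diyne-1,8-diol | CCC[C@@H](O)CC#CCC#CCO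
F2 | step 8 | (2Z,5Z,8R)-undeca-2,5-diene-1,8-diol | CCC[C@@H](O)C/C=C\C/C=C\CO
F3 | step 8 | (4R,6Z,9Z)-11-bromoundeca-6,9-dien-4-ol | CCC[C@@H](O)C/C=C\C/C=C\CBr
F4 | step 8 | N-methoxy-N-methyl-9-(trimethylsilyl)nona-5,8-diynamide | C[Si](C)(C)C#CCC#CCCCC(=O)N(C)OC
F5 | step 8 | N-methoxy-N-methylnona-5,8-diynamide | C#CCC#CCCCC(=O)N(C)OC
F6 | step 8 | (11Z,14Z,17R)-17-hydroxy-N-methoxy-N-methylicosa-11,14-dien-5,8-diynamide | CCC[C@@H](O)C/C=C\C/C=C\CC#CCC#CCCCC(=O)N(C)OC
F7 | step 7 | hexa-2,5-diyn-1-ol | C#CCC#CCO
F8 | step 7 | (11R)-tetradeca-2,5,8-triyne-1,11-diol | CCC[C@@H](O)CC#CCC#CCC#CCO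
F9 | step 7 | (4R)-14-bromotetradeca-6,9,12-triyn-4-ol | CCC[C@@H](O)CC#CCC#CCC#CCBr
F10 | step 10 | (5Z,8Z,11Z,14Z,17R)-17-hydroxyicosa-5,8,11,14-tetraenal | CCC[C@@H](O)C/C=C\C/C=C\C/C=C\C/C=C\CCCC=O
F11 | step 10 | (5Z,8Z,11Z,14Z,17R)-1-[2,4,6-tris(methoxymethoxy)phenyl]icosa-5,8,11,14-tetraene-1,17-diol | CCC[C@@H](O)C/C=C\C/C=C\C/C=C\C/C=C\CCCC(O)c1c(OCOC)cc(OCOC)cc1OCOC
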